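**Plan**

1. Labdane numbering is used: in the target the lactone carbonyl is C16 (on C13), C13=C14 is the ring alkene, C15 is the OCH2 carbon, C17 is the acid on C8 and C19 the acid on C4.
2. Retrosynthesis: the butenolide is opened at C14–C15 (and at the lactone C–O, which forms in the same operation) to a 2-methylene acid and formaldehyde. C13–C16 is cut next to carbon monoxide and the alkenyl triflate of a C13 methyl ketone. The ketone and the C17 acid go back to the two alkenes of agathic acid.
3. Forward: rings A and B arrive intact in agathic acid. C17 is oxidised first, the side chain is then cut by ozone, C16 is added by carbonylation, and the butenolide is made last by joining C14 to C15.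
4. Stereochemistry: C4, C5, C9 and C10 are those of agathic acid. C8 is set by base equilibration of the C17 aldehyde to the equatorial epimer (8βH).
5. Feature used by the key step: in the 2-methylene acid the C16 carboxyl group is cis to one hydrogen of C14 across C13=C14, so a five-membered metallacycle (Rh, O, C16, C13, C14) can form there. The acids on ring A (C19) and ring B (C17) have only sp3 hydrogens in reach, so the step is run on the unprotected triacid.

Key step: step 10

Assumption: agathic acid (1) is taken to be purchasable from natural-product suppliers; its C13 methyl carbon becomes C14 of the target, and its own C14 and C15 are lost in step 6.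

Step 1
Reactants: 1 agathic acid, (13E)-labda-8(17),13-diene-15,19-dioic acid
Product: 2 di-tert-butyl (13E)-labda-8(17),13-diene-15,19-dioate
Conditions: Me2NCH(OtBu)2 (6 equiv), toluene, 80 °C
Reagents that add atoms: N,N-dimethylformamide di-tert-butyl acetal, CN(C)C(OC(C)(C)C)OC(C)(C)C
Why: Acid-triggered tert-butyl transfer from the amide acetal to the carboxylate (ester formation by O-alkylation) should work also for the hindered axial C19 acid, and no stereocentre is touched.

Step 2
Reactants: 2 di-tert-butyl (13E)-labda-8(17),13-diene-15,19-dioate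
Product: 3 di-tert-butyl (13E)-17-hydroxy-8αH-labd-13-ene-15,19-dioate
Conditions: 9-BBN (2.5 equiv), THF, 0 to 65 °C; then NaOH, H2O2, 0 °C to rt
Reagents that add atoms: hydrogen peroxide, OO
Why: Hydroboration–oxidation: the bulky borane should add to the 1,1-disubstituted C8=C17 alkene with boron on C17 and leave the conjugated trisubstituted C13=C14 alone; hydrogen should enter C8 from the α face, away from the axial C10 methyl, so the new C8 centre is expected mainly as 8αH (axial CH2OH), which step 3 corrects.

Step 3
Reactants: 3 di-tert-butyl (13E)-17-hydroxy-8αH-labd-13-ene-15,19-dioate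
Product: 5 di-tert-butyl (13E)-17-oxo-8βH-labd-13-ene-15,19-dioate, via axial 8αH aldehyde 4 (not isolated)
Conditions: TEMPO (2,2,6,6-tetramethylpiperidin-1-oxyl, 10 mol%), PhI(OAc)2 (1.3 equiv), CH2Cl2, rt; then DBU (0.3 equiv), CH2Cl2, rt
Reagents that add atoms: none
Why: Nitroxyl-catalysed alcohol oxidation stops at the aldehyde, and DBU then equilibrates C8 through the enolate to the equatorial aldehyde, trans to the equatorial C9 chain and free of the 1,3-diaxial contact with the C10 methyl, so C8 is set under thermodynamic control.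

Step 4
Reactants: 5 di-tert-butyl (13E)-17-oxo-8βH-labd-13-ene-15,19-dioate
Product: 6 (13E)-15,19-di-tert-butoxy-15,19-dioxo-8βH-labd-13-en-17-oic acid
Conditions: NaClO2, NaH2PO4, 2-methyl-2-butene, t-BuOH/H2O, rt
Reagents that add atoms: sodium chlorite, [Na+].[O-]Cl=O
Why: Pinnick oxidation turns the aldehyde into the acid in a buffered medium that should not enolise C8, and chlorite does not attack the electron-poor enoate.

Step 5
Reactants: 6 (13E)-15,19-di-tert-butoxy-15,19-dioxo-8βH-labd-13-en-17-oic acid
Product: 7 tri-tert-butyl (13E)-8βH-labd-13-ene-15,17,19-trioate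
Conditions: Me2NCH(OtBu)2 (4 equiv), toluene, 80 °C
Reagents that add atoms: N,N-dimethylformamide di-tert-butyl acetal, CN(C)C(OC(C)(C)C)OC(C)(C)C
Why: The same tert-butyl transfer (ester formation) protects the C17 acid, so that the later enolate and palladium steps meet no acidic proton.

Step 6
Reactants: 7 tri-tert-butyl (13E)-8βH-labd-13-ene-15,17,19-trioate
Product: 8 di-tert-butyl 13-oxo-14,15-dinor-8βH-labdane-17,19-dioate (C9 side chain CH2CH2COCH3)
Conditions: O3, CH2Cl2/MeOH, −78 °C; then Me2S, −78 °C to rt
Reagents that add atoms: ozone, [O-][O+]=O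
Why: Ozonolysis with reductive work-up cleaves the only C=C left (C13=C14) and leaves C13 as a methyl ketone; the tert-butyl esters are inert.

Step 7
Reactants: 8 di-tert-butyl 13-oxo-14,15-dinor-8βH-labdane-17,19-dioate
Product: 9 alkenyl triflate, di-tert-butyl 17,19-dioate with C9 side chain CH2CH2C(OSO2CF3)=CH2
Conditions: KN(SiMe3)2 (1.1 equiv), THF, −78 °C; then PhNTf2, −78 to 0 °C
Reagents that add atoms: N-phenylbis(trifluoromethanesulfonimide), O=S(=O)(N(c1ccccc1)S(=O)(=O)C(F)(F)F)C(F)(F)F
Why: Kinetic deprotonation of the methyl ketone at the methyl group by the bulky amide at −78 °C and O-sulfonylation of the enolate (enol triflate formation) should give the terminal alkenyl triflate; the hindered ester α-hydrogen at C8 is much less acidic.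

Step 8
Reactants: 9 alkenyl triflate; 10 carbon monoxide
Product: 11 2-methylene acid, di-tert-butyl 17,19-dioate with C9 side chain CH2CH2C(=CH2)CO2H
Conditions: Pd(OAc)2 (5 mol%), PPh3 (10 mol%), CO (1 atm), KOAc, DMF/H2O, 60 °C
Reagents that add atoms: water, O
Why: Palladium-catalysed hydroxycarbonylation of an alkenyl triflate: oxidative addition to zerovalent palladium, CO insertion and capture of the acylpalladium by acetate and water give the 2-substituted acrylic acid, in which CO has become C16.

Step 9
Reactants: 11 2-methylene acid, di-tert-butyl 17,19-dioate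
Product: 12 triacid, 8βH-labdane core with free 17- and 19-acids and C9 side chain CH2CH2C(=CH2)CO2H
Conditions: CF3CO2H/CH2Cl2 (1:1), rt
Reagents that add atoms: none
Why: Acidolysis of the two tert-butyl esters through the tert-butyl cation (ester cleavage) frees the C17 and C19 acids, while the electron-poor acrylic acid should not be protonated at carbon.

Step 10
Reactants: 12 triacid; 13 formaldehyde (supplied as paraformaldehyde)
Product: 15 8βH-labd-13-en-16,15-olide-17,19-dioic acid, via Z-hydroxy triacid 14 (not isolated)
Conditions: [Cp*RhCl2]2 (5 mol%), AgSbF6 (20 mol%), NaOAc (30 mol%), (CH2O)n (5 equiv), 1,4-dioxane, 90 °C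
Reagents that add atoms: none
Why: Proposed new method: the cationic Cp*Rh catalyst (trivalent rhodium, no change of oxidation state in the cycle) should take, with carboxylate assistance, the one C14 hydrogen that stands cis to the C16 carboxyl group and give a five-membered rhodacycle (Rh, O, C16, C13, C14); formaldehyde then inserts into the Rh–C14 bond, which forms C14–C15, and protonolysis frees the (Z)-hydroxy acid 14. The closest known reaction type is the Cp*Rh-catalysed ortho C–H addition of benzoic acids to aldehydes that ends in phthalides, and the same catalysts are known to metalate the cis β-hydrogen of 2-substituted acrylic acids in annulations with alkynes and alkenes. The butenolide ring (O, C16, C13, C14, C15) is completed in the same operation by 5-exo-trig lactonisation, because C15 and its hydroxyl are delivered cis to C16. No stereocentre is formed, and the Z geometry of C13=C14 that the ring needs is fixed by the metallacycle. The step needs site selectivity among three carboxylic acids: only the C16 acid has an sp2 C–H in reach, the C17 and C19 acids face sp3 hydrogens that this catalyst should not cleave, and the product has no such C–H left, so it cannot react again.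

**Compound list**

1 | agathic acid, (13E)-labda-8(17),13-diene-15,19-dioic acid (4β-CO2H axial, 4α-CH3, 5α-H, 9α-H, 10β-CH3) | C[C@]12CCC[C@](C)(C(=O)O)[C@@H]1CCC(=C)[C@@H]2CC/C(C)=C/C(=O)O | starting material
2 | di-tert-butyl (13E)-labda-8(17),13-diene-15,19-dioate | C[C@]12CCC[C@](C)(C(=O)OC(C)(C)C)[C@@H]1CCC(=C)[C@@H]2CC/C(C)=C/C(=O)OC(C)(C)C | intermediate
3 | di-tert-butyl (13E)-17-hydroxy-8αH-labd-13-ene-15,19-dioate (CH2OH on C8 β, axial) | C[C@]12CCC[C@](C)(C(=O)OC(C)(C)C)[C@@H]1CC[C@H](CO)[C@@H]2CC/C(C)=C/C(=O)OC(C)(C)C | intermediate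
4 | di-tert-butyl (13E)-17-oxo-8αH-labd-13-ene-15,19-dioate (axial CHO) | C[C@]12CCC[C@](C)(C(=O)OC(C)(C)C)[C@@H]1CC[C@H](C=O)[C@@H]2CC/C(C)=C/C(=O)OC(C)(C)C | intermediate
5 | di-tert-butyl (13E)-17-oxo-8βH-labd-13-ene-15,19-dioate (equatorial CHO, α) | C[C@]12CCC[C@](C)(C(=O)OC(C)(C)C)[C@@H]1CC[C@@H](C=O)[C@@H]2CC/C(C)=C/C(=O)OC(C)(C)C | intermediate
6 | (13E)-15,19-di-tert-butoxy-15,19-dioxo-8βH-labd-13-en-17-oic acid | C[C@]12CCC[C@](C)(C(=O)OC(C)(C)C)[C@@H]1CC[C@@H](C(=O)O)[C@@H]2CC/C(C)=C/C(=O)OC(C)(C)C | intermediate
7 | tri-tert-butyl (13E)-8βH-labd-13-ene-15,17,19-trioate | C[C@]12CCC[C@](C)(C(=O)OC(C)(C)C)[C@@H]1CC[C@@H](C(=O)OC(C)(C)C)[C@@H]2CC/C(C)=C/C(=O)OC(C)(C)C | intermediate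
8 | di-tert-butyl 13-oxo-14,15-dinor-8βH-labdane-17,19-dioate (C9 side chain CH2CH2COCH3) | C[C@]12CCC[C@](C)(C(=O)OC(C)(C)C)[C@@H]1CC[C@@H](C(=O)OC(C)(C)C)[C@@H]2CCC(C)=O | intermediate
9 | alkenyl triflate: 8βH-labdane core, di-tert-butyl 17,19-dioate, C9 side chain CH2CH2C(OSO2CF3)=CH2 | C[C@]12CCC[C@](C)(C(=O)OC(C)(C)C)[C@@H]1CC[C@@H](C(=O)OC(C)(C)C)[C@@H]2CCC(=C)OS(=O)(=O)C(F)(F)F | intermediate
10 | carbon monoxide | [C-]#[O+] | starting material
11 | 2-methylene acid: 8βH-labdane core, di-tert-butyl 17,19-dioate, C9 side chain CH2CH2C(=CH2)CO2H | C[C@]12CCC[C@](C)(C(=O)OC(C)(C)C)[C@@H]1CC[C@@H](C(=O)OC(C)(C)C)[C@@H]2CCC(=C)C(=O)O | intermediate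
12 | triacid: 8βH-labdane core, free 17- and 19-acids, C9 side chain CH2CH2C(=CH2)CO2H | C[C@]12CCC[C@](C)(C(=O)O)[C@@H]1CC[C@@H](C(=O)O)[C@@H]2CCC(=C)C(=O)O | intermediate
13 | formaldehyde (supplied as paraformaldehyde) | C=O | starting material
14 | (Z)-hydroxy triacid: as 12 but with C9 side chain CH2CH2C(CO2H)=CHCH2OH, CH2OH cis to CO2H | C[C@]12CCC[C@](C)(C(=O)O)[C@@H]1CC[C@@H](C(=O)O)[C@@H]2CC/C(C(=O)O)=C/CO | intermediate
15 | 8βH-labd-13-en-16,15-olide-17,19-dioic acid (4β-CO2H, 4α-CH3, 5α-H, 8α-CO2H equatorial, 9α-H, 10β-CH3) | C[C@]12CCC[C@](C)(C(=O)O)[C@@H]1CC[C@@H](C(=O)O)[C@@H]2CCC1=CCOC1=O | target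

**Step count**

Total steps: 10. Longest linear sequence: 10 steps (1 to 15).

**Steps most likely to fail**

1. Step 10 (Proposed new method). The rhodium–C14 bond may be protonated back faster than it adds to formaldehyde, the three carboxylate groups may bind the catalyst so firmly that turnover stops, and the acrylic acid may oligomerise on heating. The fallback uses known chemistry and closes the ring by metathesis at C13=C14 instead. It sets out from 11. O-Allylation of the carboxylate (allyl bromide, K2CO3, DMF) gives the allyl 2-methylene ester F1. Ring-closing metathesis with the second-generation Grubbs catalyst RuCl2(=CHPh)(PCy3)(H2IMes) in toluene at 80 °C gives the butenolide di-tert-butyl ester F2 with loss of ethene. CF3CO2H in CH2Cl2 then cleaves both esters, and the fallback comes back to the route at 15. In this fallback the CH= and OCH2 carbons of the ring come from the allyl group.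

2. Step 2. Hydroboration of the hindered exocyclic alkene may be slow or incomplete, and the conjugated ester may be partly reduced on prolonged heating with the borane. The fallback sets out from 2. Ozone (one equivalent, CH2Cl2, −78 °C, then Me2S) should cleave the electron-rich C8=C17 bond in preference to the conjugated C13=C14 and give the 8-ketone F3. A Wittig reaction with Ph3P=CHOMe (from (methoxymethyl)triphenylphosphonium chloride and KOtBu, THF) gives the enol ether F4. Hydrolysis with aqueous HCl in THF gives the aldehyde, which should equilibrate in the acid to the equatorial epimer, so the fallback comes back to the route at 5.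

3. Step 8. The alkenyl triflate may be lost by hydrolysis or elimination before oxidative addition, and the acrylic acid may polymerise under the warm basic conditions. The fallback sets out from 9. Reductive carboxylation with carbon dioxide (NiBr2(bpy), Mn powder, Et4NI, CO2 1 atm, DMA, rt), a known reaction of alkenyl triflates, gives 11 after acidic work-up, where the route is rejoined; no new compound is made (F0).

**Further compounds**

F1 | step 10 | allyl 2-methylene ester: 8βH-labdane core, di-tert-butyl 17,19-dioate, C9 side chain CH2CH2C(=CH2)CO2CH2CH=CH2 | C[C@]12CCC[C@](C)(C(=O)OC(C)(C)C)[C@@H]1CC[C@@H](C(=O)OC(C)(C)C)[C@@H]2CCC(=C)C(=O)OCC=C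
F2 | step 10 | butenolide di-tert-butyl ester: di-tert-butyl 8βH-labd-13-en-16,15-olide-17,19-dioate | C[C@]12CCC[C@](C)(C(=O)OC(C)(C)C)[C@@H]1CC[C@@H](C(=O)OC(C)(C)C)[C@@H]2CCC1=CCOC1=O
F3 | step 2 | 8-ketone: di-tert-butyl (13E)-8-oxo-17-norlabd-13-ene-15,19-dioate | C[C@]12CCC[C@](C)(C(=O)OC(C)(C)C)[C@@H]1CCC(=O)[C@@H]2CC/C(C)=C/C(=O)OC(C)(C)C
F4 | step 2 | enol ether: di-tert-butyl (13E)-17-methoxylabda-8(17),13-diene-15,19-dioate (mixture of C8=C17 geometric isomers) | C[C@]12CCC[C@](C)(C(=O)OC(C)(C)C)[C@@H]1CCC(=COC)[C@@H]2CC/C(C)=C/C(=O)OC(C)(C)C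
F0 | step 8 | none | none
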